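The data stem from a simulated flask for an exercise; noise was put on by code.

Count the product of each earlier run as a fraction of the recipe's charge of starting material, not of its own charge, before arguing about the four flasks.

| setting | beta | eta | alpha | gamma | south-east | north-west | west | east |
|---|---|---|---|---|---|---|---|---|
| starting material | 0.010 M | 0.014 M | 0.022 M | 0.010 M | 0.010 M (fed, over 3.00 min) | 0.010 M | 0.010 M | 0.010 M |
| reagent | 0.040 M | 0.040 M | 0.040 M | 0.040 M | 0.0400 M | 0.0400 M | 0.0400 M (fed, over 3.00 min) | 0.0400 M |
| free catalyst | 0.50 mM | 0.50 mM | 0.50 mM | 0.75 mM | 0.50 mM | 0.50 mM | 0.50 mM | 0.50 mM |
| remark | run made earlier | run made earlier | run made earlier | run made earlier | all but starting material at the start; starting material goes in evenly over 3.00 min, the run ends at 3.0 min | everything together in a closed stirred flask, run for 3.0 min | a stirred flask in which reagent is dosed at a steady rate over 3.00 min without added volume, worked up at 3.0 min | a single well-mixed tank run continuously and read at steady state, 3.0 min in it on average |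
| time |  |  |  |  | 3.0 min | 3.0 min | 3.0 min |  |

beta run (percent of the starting material charged): time / s: product / % = 15.0: 15.9; 30.0: 31.7; 50.0: 48.6; 60.0: 56.3; 80.0: 70.2; 90.0: 75.9; 120: 91.1

eta run (percent of the starting material charged): time / min: product / % = 0.333: 16.5; 0.667: 28.1; 1.00: 39.1; 1.33: 50.0; 1.50: 54.5; 2.00: 66.3; 2.50: 75.7

alpha run (percent of the starting material charged): time / min: product / % = 0.167: 7.1; 0.333: 10.4; 0.667: 18.2; 1.00: 24.4; 1.33: 31.2; 2.00: 42.2; 2.50: 47.5

gamma run (percent of the starting material charged): time / min: product / % = 0.500: 43.1; 1.00: 75.9; 1.33: 90.1; 2.00: 96.7; 2.50: 95.9

(readings scatter by 1 percentage point)

- the set-up with the highest amount of product at the outlet or at the end, in percent of the starting material put in ("none" if the first two lie within 2 percentage points) (south-east / north-west / west / east / none)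
- amount of product at the outlet or at the end, in percent of the starting material put in, south-east
- amount of product at the outlet or at the end, in percent of the starting material put in, north-west
- amount of product at the outlet or at the end, in percent of the starting material put in, west
- amount of product at the outlet or at the end, in percent of the starting material put in, east

- the stated concentrations are those of everything mixed, before any reaction; amounts are the same in each set-up
- the feed brings no volume worth counting
- the earlier runs were made in a closed, stirred flask

Two chemists dispute the west flask, where reagent is dosed over 3.00 min while starting material and free catalyst stand from the start. The first chemist takes the rate as first order in reagent. The dose holds on average half of the reagent charge, and that average already contains the nearly empty start, so on that view 3.0 min of west count as 1.50 min of beta, where beta read 75.9 %.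

The second chemist, whose reckoning I hold to, reads alpha instead. Alpha's 47.5 % at 2.50 min, on a charge 2.20 times the recipe's, is 105 % of the recipe's charge. Call this the reach, the product made by 0.50 mM of free catalyst in that time with starting material in excess, as a fraction of the recipe's charge. Eta gives 106 % at 2.50 min. The reach is more than the recipe's charge, so I expect west to finish beside north-west, near gamma's late 95.9 %, and the best to be none. But beta, eta, alpha and gamma each held 0.040 M of reagent, so this reckoning rests on an untested order.

The forecast, which sides with the first chemist, gives 91 % for south-east, 95.5 % for north-west, 60 % for west (range 40 % to 90 %), lower than that beta reading, and 87 % for east, with best north-west, and grants: “Reagent order is untested because reagent was never varied.”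

The flasks give 95.3 % for south-east, 97.1 % for north-west, 97.6 % for west and 95.3 % for east. West and north-west lie 0.50 percentage points apart, so the best is none.

    reagent + free catalyst → catalyst intermediate A (k = 32.6 L mol⁻¹ s⁻¹)
    catalyst intermediate A ⇌ by-product + catalyst intermediate B (K = 0.0314 M, k = 5.30 s⁻¹)
    starting material + catalyst intermediate B → catalyst intermediate C (k = 6960 L mol⁻¹ s⁻¹)
    catalyst intermediate C → free catalyst + product (k = 0.341 s⁻¹)
    2 catalyst intermediate C → spent catalyst (k = 22.0 L mol⁻¹ s⁻¹)

In west at 1.46 min, free catalyst has a half-life of 1.5 s by its step with reagent, far shorter than the 0.76 min of starting material by its step with catalyst intermediate B. At 3.00 min west holds 0 % of starting material, the limiting reagent, and 74 % of its reagent charge, with its 97.6 % of product below the reach of 105 %. The first chemist's expectation of a lower yield finds its region in the west flask with reagent at 1.60 equiv, which ended at 74.9 % with 22 % of its starting material left. With starting material raised to 0.025 M, the reach, read at 2.50 min, gives 41.8 %, and that west flask held 43.3 % at 3.00 min.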